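Ring B is a resorcylate of the 3-methylorsellinate type, and its C3a–C7a bond is the aldol bond of the polyketide fold; the route cuts there. One base-induced aldol condensation–aromatisation of a diketo-dioxinone closes ring B, leaves C1 and O7 tied in an isopropylidene ester, frees only the C5 hydroxyl for methylation and delivers C3 as an aldehyde acetal. The precursor is a 2,2-dimethyl-1,3-dioxin-4-one whose side chain carries a 3,5-diketone, a terminal dimethoxymethyl group and a benzyloxymethyl branch (the future C6 substituent), so that the benzylic oxygen for the ring A ester is in place before ring B exists. The lactol centre C3 is fixed last by acylative dynamic kinetic resolution.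

Key step: step 4

Assumption: the C3 lactol epimerises by ring–chain tautomerism (through the achiral 2-formylbenzoic acid form) in the presence of base or protic nucleophiles, so it is fixed as an O-acyl lactol and liberated only in the last step in a neutral, anhydrous medium; the target is to be isolated and stored cold and base-free.

Step 1
Reactants: 1 2,2,6-trimethyl-4H-1,3-dioxin-4-one; 2 benzyl chloromethyl ether
Product: 3 6-[2-(benzyloxy)ethyl]-2,2-dimethyl-4H-1,3-dioxin-4-one
Conditions: LiN(iPr)2, THF, −78 °C; then 2, DMPU, −78 → −40 °C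
Reagents that add atoms: none
Why: γ-Alkylation of a dioxinone lithium dienolate: kinetic deprotonation of the ring methyl gives the dienolate, which reacts at its terminal carbon with the reactive α-chloro ether in an SN2 alkoxymethylation.

Step 2
Reactants: 3 6-[2-(benzyloxy)ethyl]-2,2-dimethyl-4H-1,3-dioxin-4-one; 4 acetyl chloride
Product: 5 6-[1-(benzyloxy)-3-oxobutan-2-yl]-2,2-dimethyl-4H-1,3-dioxin-4-one (racemic)
Conditions: LiN(SiMe3)2 (2.2 equiv), THF, −78 °C; then 4, −78 °C; AcOH quench
Reagents that add atoms: none
Why: C-Acylation of the dioxinone lithium dienolate at its γ-carbon with an acid chloride (crossed Claisen-type acylation); the second equivalent of base stores the more acidic product as its enolate, the low temperature holds back β-elimination of benzyl oxide, and the new centre is racemic and labile, which does not matter because it becomes an aromatic carbon.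

Step 3
Reactants: 5 6-[1-(benzyloxy)-3-oxobutan-2-yl]-2,2-dimethyl-4H-1,3-dioxin-4-one; 6 methyl dimethoxyacetate
Product: 7 6-[1-(benzyloxy)-6,6-dimethoxy-3,5-dioxohexan-2-yl]-2,2-dimethyl-4H-1,3-dioxin-4-one (racemic keto–enol mixture used crude)
Conditions: LiN(iPr)2 (3.1 equiv), THF, −78 °C; then 6, −78 → −40 °C; AcOH quench, cold aqueous work-up
Reagents that add atoms: none
Why: Dianion Claisen condensation: the base removes first the doubly activated methine proton and then a methyl proton, the more reactive terminal enolate attacks the alkoxy-activated ester, and the third equivalent of base takes up the acidic 1,3-diketone that results.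

Step 4
Reactants: 7 6-[1-(benzyloxy)-6,6-dimethoxy-3,5-dioxohexan-2-yl]-2,2-dimethyl-4H-1,3-dioxin-4-one
Product: 9 8-[(benzyloxy)methyl]-5-(dimethoxymethyl)-7-hydroxy-2,2-dimethyl-4H-benzo[d][1,3]dioxin-4-one, via cyclic aldol adduct 8 (not isolated)
Conditions: Et3N, CH2Cl2, 0 °C → rt
Reagents that add atoms: none
Why: Et3N converts 7 into its extended enolate, and the dioxinone α-carbon (the future C7a) adds to the ketone next to the dimethoxymethyl group (the future C3a); adduct 8 then loses water by E1cB and the remaining ring ketone (the future C5 oxygen) enolises, which makes ring B aromatic. The closest known reaction type is the base-mediated biomimetic aldol aromatisation of diketo-dioxinones to isopropylidene-protected resorcylates, which includes substrates with a substituent on the carbon between dioxinone and ketone. Ring B closes in the 6-(enolendo)-exo-trig mode, and no stereocentre remains, because the two centres of 8 are lost on aromatisation. The step needs C–C closure in preference to O-acylation (pyranone formation) and to β-elimination of benzyl oxide from the enolate at the branch carbon. The dioxinone holds the carboxyl carbon as a vinylogous ester that does not acylate at room temperature, the α-keto acetal is the most electrophilic carbonyl of the chain, and benzyl oxide is a poor leaving group from a doubly stabilised anion, so the intramolecular aldol should win. The fused dioxinone leaves C1 and O7 masked and only the C5 hydroxyl free.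

Step 5
Reactants: 9 8-[(benzyloxy)methyl]-5-(dimethoxymethyl)-7-hydroxy-2,2-dimethyl-4H-benzo[d][1,3]dioxin-4-one
Product: 10 8-[(benzyloxy)methyl]-5-(dimethoxymethyl)-7-methoxy-2,2-dimethyl-4H-benzo[d][1,3]dioxin-4-one
Conditions: MeI, K2CO3, acetone, 40 °C
Reagents that add atoms: iodomethane, CI
Why: Williamson ether synthesis on the only free phenol, which is para to the ester carbonyl and therefore acidic, while the dioxinone and the acetal are inert to K2CO3 in acetone.

Step 6
Reactants: 10 8-[(benzyloxy)methyl]-5-(dimethoxymethyl)-7-methoxy-2,2-dimethyl-4H-benzo[d][1,3]dioxin-4-one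
Product: 11 5-(dimethoxymethyl)-8-(hydroxymethyl)-7-methoxy-2,2-dimethyl-4H-benzo[d][1,3]dioxin-4-one
Conditions: H2 (1 atm), 10% Pd/C, EtOAc, rt
Reagents that add atoms: none
Why: Catalytic hydrogenolysis of the benzyl ether cleaves the unhindered PhCH2–O bond, whereas the ArCH2–O bond between two ortho substituents and the acetal C–O bonds react far more slowly in neutral EtOAc.

Step 7
Reactants: 12 atraric acid (methyl 2,4-dihydroxy-3,6-dimethylbenzoate)
Product: 13 methyl 2-hydroxy-4-methoxy-3,6-dimethylbenzoate
Conditions: MeI (1.05 equiv), K2CO3, acetone, reflux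
Reagents that add atoms: iodomethane, CI
Why: Williamson methylation selective for the 4-hydroxyl, because the 2-hydroxyl is locked in a hydrogen bond to the ester carbonyl and is flanked by a methyl group.

Step 8
Reactants: 13 methyl 2-hydroxy-4-methoxy-3,6-dimethylbenzoate
Product: 14 2-hydroxy-4-methoxy-3,6-dimethylbenzoic acid
Conditions: KOH, DMSO–H2O, 80 °C; then 1 M HCl, 0 °C
Reagents that add atoms: potassium hydroxide, [K+].[OH-]
Why: Saponification (acyl–oxygen cleavage) of the hindered salicylate in aqueous DMSO, where hydroxide is poorly solvated and reactive, with cold acidification to avoid decarboxylation of the electron-rich acid.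

Step 9
Reactants: 11 5-(dimethoxymethyl)-8-(hydroxymethyl)-7-methoxy-2,2-dimethyl-4H-benzo[d][1,3]dioxin-4-one; 14 2-hydroxy-4-methoxy-3,6-dimethylbenzoic acid
Product: 15 [5-(dimethoxymethyl)-7-methoxy-2,2-dimethyl-4-oxo-4H-benzo[d][1,3]dioxin-8-yl]methyl 2-hydroxy-4-methoxy-3,6-dimethylbenzoate
Conditions: PPh3, DIAD, THF, 0 °C → rt
Reagents that add atoms: none
Why: Mitsunobu esterification: the primary benzylic alcohol is activated as its oxyphosphonium ion and displaced by the carboxylate, so the hindered carbonyl of 14 never has to be attacked, and the chelated phenol, far less acidic than the carboxylic acid, does not compete.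

Step 10
Reactants: 15 [5-(dimethoxymethyl)-7-methoxy-2,2-dimethyl-4-oxo-4H-benzo[d][1,3]dioxin-8-yl]methyl 2-hydroxy-4-methoxy-3,6-dimethylbenzoate
Product: 17 racemic (3,7-dihydroxy-5-methoxy-1-oxo-1,3-dihydroisobenzofuran-6-yl)methyl 2-hydroxy-4-methoxy-3,6-dimethylbenzoate, via aldehyde 16 (not isolated)
Conditions: 2 M HCl (aq), THF, rt → 40 °C
Reagents that add atoms: water, O
Why: Acid hydrolysis of the acetal gives aldehyde 16, whose hydrate attacks the neighbouring dioxinone carbonyl in a 5-exo-trig acyl transfer (the pseudo-acid closure known for 2-formylbenzoate esters) and expels acetone and the C7 phenol; the lactol centre forms as the racemate, and the ring A ester survives because its carbonyl is hindered and its benzylic C–O bond sits para to the electron-poor C3 carbon.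

Step 11
Reactants: 17 racemic (3,7-dihydroxy-5-methoxy-1-oxo-1,3-dihydroisobenzofuran-6-yl)methyl 2-hydroxy-4-methoxy-3,6-dimethylbenzoate
Product: 18 [(3R)-7-hydroxy-5-methoxy-1-oxo-3-(propanoyloxy)-1,3-dihydroisobenzofuran-6-yl]methyl 2-hydroxy-4-methoxy-3,6-dimethylbenzoate
Conditions: benzotetramisole [BTM] (5 mol %; enantiomer chosen for the 3R ester), (EtCO)2O (1.2 equiv), iPr2NEt (1.2 equiv), CHCl3, −20 °C
Reagents that add atoms: propionic anhydride, CCC(=O)OC(=O)CC
Why: Acylative dynamic kinetic resolution of a lactol by a chiral isothiourea: base-mediated ring–chain tautomerism racemises C3 faster than the slow enantiomer is acylated, and the acyl-isothiouronium from the chosen BTM enantiomer should transfer the propanoyl group to the 3R lactol (arene stacked on the catalyst, as with benzylic alcohols), which sets C3 as R; the two phenols are hindered and hydrogen-bonded to carbonyl groups and should not compete, and the sense of the resolution is checked on a model lactol.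

Step 12
Reactants: 18 [(3R)-7-hydroxy-5-methoxy-1-oxo-3-(propanoyloxy)-1,3-dihydroisobenzofuran-6-yl]methyl 2-hydroxy-4-methoxy-3,6-dimethylbenzoate
Product: 19 [(3R)-3,7-dihydroxy-5-methoxy-1-oxo-1,3-dihydroisobenzofuran-6-yl]methyl 2-hydroxy-4-methoxy-3,6-dimethylbenzoate
Conditions: immobilised Candida antarctica lipase B, n-BuOH (3 equiv), MTBE, 4 → 20 °C; filter, concentrate cold
Reagents that add atoms: none
Why: Lipase-catalysed transesterification (alcoholysis) of the lactol ester: the enzyme attacks the propanoyl carbonyl, so the C3–O bond is never broken and the lactol leaves as the neutral alcohol with retention; the neutral, base-free, anhydrous medium holds back ring–chain epimerisation, the hindered aryl ester and the phenols are not lipase substrates, and the 3R ester is the enantiomer that the empirical model for lipases with secondary alcohols predicts to be accepted.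

Compound list
1 | 2,2,6-trimethyl-4H-1,3-dioxin-4-one | CC1=CC(=O)OC(C)(C)O1 | starting material
2 | benzyl chloromethyl ether | ClCOCc1ccccc1 | starting material
3 | 6-[2-(benzyloxy)ethyl]-2,2-dimethyl-4H-1,3-dioxin-4-one | O=C1C=C(CCOCc2ccccc2)OC(C)(C)O1 | intermediate
4 | acetyl chloride | CC(Cl)=O | starting material
5 | 6-[1-(benzyloxy)-3-oxobutan-2-yl]-2,2-dimethyl-4H-1,3-dioxin-4-one (racemic) | CC(=O)C(COCc1ccccc1)C1=CC(=O)OC(C)(C)O1 | intermediate
6 | methyl dimethoxyacetate | COC(OC)C(=O)OC | starting material
7 | 6-[1-(benzyloxy)-6,6-dimethoxy-3,5-dioxohexan-2-yl]-2,2-dimethyl-4H-1,3-dioxin-4-one (racemic, keto–enol mixture) | COC(OC)C(=O)CC(=O)C(COCc1ccccc1)C1=CC(=O)OC(C)(C)O1 | intermediate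
8 | 8-[(benzyloxy)methyl]-5-(dimethoxymethyl)-5-hydroxy-2,2-dimethyl-5,6-dihydro-4H-benzo[d][1,3]dioxine-4,7(8H)-dione (cyclic aldol adduct, diastereomer mixture) | CC1(C)OC(=O)C2=C(O1)C(COCc1ccccc1)C(=O)CC2(O)C(OC)OC | intermediate
9 | 8-[(benzyloxy)methyl]-5-(dimethoxymethyl)-7-hydroxy-2,2-dimethyl-4H-benzo[d][1,3]dioxin-4-one | CC1(C)OC(=O)c2c(C(OC)OC)cc(O)c(COCc3ccccc3)c2O1 | intermediate
10 | 8-[(benzyloxy)methyl]-5-(dimethoxymethyl)-7-methoxy-2,2-dimethyl-4H-benzo[d][1,3]dioxin-4-one | CC1(C)OC(=O)c2c(C(OC)OC)cc(OC)c(COCc3ccccc3)c2O1 | intermediate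
11 | 5-(dimethoxymethyl)-8-(hydroxymethyl)-7-methoxy-2,2-dimethyl-4H-benzo[d][1,3]dioxin-4-one | CC1(C)OC(=O)c2c(C(OC)OC)cc(OC)c(CO)c2O1 | intermediate
12 | atraric acid (methyl 2,4-dihydroxy-3,6-dimethylbenzoate) | COC(=O)c1c(C)cc(O)c(C)c1O | starting material
13 | methyl 2-hydroxy-4-methoxy-3,6-dimethylbenzoate | COC(=O)c1c(C)cc(OC)c(C)c1O | intermediate
14 | 2-hydroxy-4-methoxy-3,6-dimethylbenzoic acid | OC(=O)c1c(C)cc(OC)c(C)c1O | intermediate
15 | [5-(dimethoxymethyl)-7-methoxy-2,2-dimethyl-4-oxo-4H-benzo[d][1,3]dioxin-8-yl]methyl 2-hydroxy-4-methoxy-3,6-dimethylbenzoate | CC1(C)OC(=O)c2c(C(OC)OC)cc(OC)c(COC(=O)c3c(C)cc(OC)c(C)c3O)c2O1 | intermediate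
16 | (5-formyl-7-methoxy-2,2-dimethyl-4-oxo-4H-benzo[d][1,3]dioxin-8-yl)methyl 2-hydroxy-4-methoxy-3,6-dimethylbenzoate | CC1(C)OC(=O)c2c(C=O)cc(OC)c(COC(=O)c3c(C)cc(OC)c(C)c3O)c2O1 | intermediate
17 | racemic (3,7-dihydroxy-5-methoxy-1-oxo-1,3-dihydroisobenzofuran-6-yl)methyl 2-hydroxy-4-methoxy-3,6-dimethylbenzoate | COc1cc(C)c(C(=O)OCc2c(OC)cc3c(c2O)C(=O)OC3O)c(O)c1C | intermediate
18 | [(3R)-7-hydroxy-5-methoxy-1-oxo-3-(propanoyloxy)-1,3-dihydroisobenzofuran-6-yl]methyl 2-hydroxy-4-methoxy-3,6-dimethylbenzoate | COc1cc(C)c(C(=O)OCc2c(OC)cc3c(c2O)C(=O)O[C@H]3OC(=O)CC)c(O)c1C | intermediate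
19 | [(3R)-3,7-dihydroxy-5-methoxy-1-oxo-1,3-dihydroisobenzofuran-6-yl]methyl 2-hydroxy-4-methoxy-3,6-dimethylbenzoate | COc1cc(C)c(C(=O)OCc2c(OC)cc3c(c2O)C(=O)O[C@H]3O)c(O)c1C | target

Total step count: 12. Longest linear sequence: 10 steps (steps 1–6 and 9–12); steps 7 and 8 form the ring A branch.

Steps most likely to fail

Step 4. β-Elimination of benzyl alcohol from the enolate at the branch carbon, or O-cyclisation to a pyranone, may outrun the aldol ring closure; the same elimination also threatens the enolates of steps 2 and 3. The fallback introduces the oxygenated carbon only after aromatisation, so that no enolate carries a β-leaving group. It sets out from 1: γ-acetylation with 4 (LiN(SiMe3)2, THF, −78 °C) gives 2,2-dimethyl-6-(2-oxopropyl)-4H-1,3-dioxin-4-one F1. Dianion Claisen condensation of F1 with 6 gives 6-(5,5-dimethoxy-2,4-dioxopentyl)-2,2-dimethyl-4H-1,3-dioxin-4-one F2. Et3N in CH2Cl2 should aromatise F2 to 5-(dimethoxymethyl)-7-hydroxy-2,2-dimethyl-4H-benzo[d][1,3]dioxin-4-one F3. Magnesium-mediated ortho-formylation of the phenol (MgCl2, Et3N, paraformaldehyde, MeCN, reflux; Casnati–Skattebøl reaction) should go to C8, the ortho position between the two oxygens and away from the bulky acetal, and give 5-(dimethoxymethyl)-7-hydroxy-2,2-dimethyl-4-oxo-4H-benzo[d][1,3]dioxine-8-carbaldehyde F4. O-Methylation (MeI, K2CO3, acetone) gives 5-(dimethoxymethyl)-7-methoxy-2,2-dimethyl-4-oxo-4H-benzo[d][1,3]dioxine-8-carbaldehyde F5, and NaBH4 (MeOH–THF, 0 °C) reduces the aldehyde to the benzylic alcohol. The route is rejoined at 11, and the hydrogenolysis of step 6 is no longer needed.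

Step 11. A phenol may be acylated instead of the lactol, the amine base may deprotonate the C7 phenol and trigger loss of the ring A carboxylate through an ortho-quinone methide, or racemisation may be too slow for high enantioselectivity. The fallback is a base-free biocatalytic dynamic kinetic resolution that sets out from 17 and comes back at 18: immobilised Candida antarctica lipase B or Burkholderia cepacia lipase, vinyl propionate, toluene, 40 °C, with a trace of acetic acid to keep the lactol equilibrating through its open form. Lipases do not acylate hindered chelated phenols, and the empirical model for lipases with secondary alcohols (larger benzo side against smaller ring-oxygen side) predicts the 3R ester.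

Step 12. The enzyme may turn over the bulky lactol ester so slowly that the liberated lactol epimerises by ring–chain tautomerism during the reaction. The fallback avoids the ester altogether: it sets out from racemic 17 and arrives at 19 by preparative chiral supercritical-fluid chromatography on an immobilised amylose tris(3,5-dimethylphenylcarbamate) phase (CO2–MeCN with 0.1% formic acid, column at 10 °C). The wrong enantiomer is recycled through ring–chain equilibration.

Further compounds
F1 | step 4 | 2,2-dimethyl-6-(2-oxopropyl)-4H-1,3-dioxin-4-one | CC(=O)CC1=CC(=O)OC(C)(C)O1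
F2 | step 4 | 6-(5,5-dimethoxy-2,4-dioxopentyl)-2,2-dimethyl-4H-1,3-dioxin-4-one | COC(OC)C(=O)CC(=O)CC1=CC(=O)OC(C)(C)O1
F3 | step 4 | 5-(dimethoxymethyl)-7-hydroxy-2,2-dimethyl-4H-benzo[d][1,3]dioxin-4-one | CC1(C)OC(=O)c2c(C(OC)OC)cc(O)cc2O1
F4 | step 4 | 5-(dimethoxymethyl)-7-hydroxy-2,2-dimethyl-4-oxo-4H-benzo[d][1,3]dioxine-8-carbaldehyde | CC1(C)OC(=O)c2c(C(OC)OC)cc(O)c(C=O)c2O1
F5 | step 4 | 5-(dimethoxymethyl)-7-methoxy-2,2-dimethyl-4-oxo-4H-benzo[d][1,3]dioxine-8-carbaldehyde | CC1(C)OC(=O)c2c(C(OC)OC)cc(OC)c(C=O)c2O1
F0 | step 11 | none | none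
F0 | step 12 | none | none
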